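**Strategy.** The route rests on cutting the O–C16(=O)–C15(=C17H2) bridge that spans C14 and C1 of the 14-membered ring (cembrane numbering) back to carbon monoxide and a macrocyclic homopropargylic alcohol. A single palladium-catalysed cyclocarbonylation forms O–C16 and C16–C15 and closes the cis-fused α-methylene-γ-butyrolactone, so the electrophilic exocyclic enoate is made after every basic and nucleophilic operation. The precursor is the carbocycle that already holds the 3,4-epoxide, the 7E alkene, the C12 methyl, a C13 silyl ether, the free C14 hydroxyl and a cis C1 ethynyl group. It is assembled by an auxiliary-controlled syn-aldol (C1–C14), a B-alkyl Suzuki ring closure (C8–C9) and an Ohira–Bestmann alkynylation.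

Key step: step 22

Remark: cembrane numbering is used throughout (ring C1–C14; C15, C16, C17 are the ethynyl/lactone carbons; methyls on C4, C8, C12) and the target is read as 1S,3R,4R,7E,12S,13R,14R with a cis-fused lactone; C13 is carried as a TBS ether and C14 as a TES ether until step 21, so that the free C14 hydroxyl (1,4 to the epoxide and vicinal to the silyl ether) exists only just before the carbonylation.

**Route**

Step 1
Reactants: 1 (R)-4-benzyloxazolidin-2-one; 2 bromoacetyl bromide
Product: 3 (R)-4-benzyl-3-(bromoacetyl)oxazolidin-2-one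
Conditions: n-BuLi, THF, −78 °C; then 2, −78 → 0 °C
Reagents that add atoms: none
Why: N-acylation of the lithiated oxazolidinone by the acid bromide is a standard acyl substitution that leaves the auxiliary stereocentre untouched.

Step 2
Reactants: 3
Product: 5 (R)-4-benzyl-3-[(triphenylphosphoranylidene)acetyl]oxazolidin-2-one, via phosphonium bromide 4 (not isolated)
Conditions: PPh3, toluene, rt; then 1 M aq. NaOH, CH2Cl2, 0 °C
Reagents that add atoms: triphenylphosphine, c1ccccc1P(c1ccccc1)c1ccccc1
Why: SN2 displacement of the activated α-bromide by the phosphine and deprotonation of the acidic acylphosphonium salt should give the stabilised Wittig ylide.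

Step 3
Reactants: 6 pent-3-yn-1-ol
Product: 7 5-bromopent-2-yne
Conditions: CBr4, PPh3, CH2Cl2, 0 °C
Reagents that add atoms: carbon tetrabromide, BrC(Br)(Br)Br
Why: Appel bromination of an unhindered primary alcohol.

Step 4
Reactants: 7 5-bromopent-2-yne; 8 ethyl but-2-ynoate
Product: 10 ethyl (2E)-3-methyloct-2-en-6-ynoate, via pent-3-ynylmagnesium bromide 9 (not isolated)
Conditions: Mg, THF, rt; CuBr·SMe2 (1 equiv), THF, −40 °C; 8, −78 °C; aq. NH4Cl at −78 °C
Reagents that add atoms: none
Why: The Grignard-derived organocopper adds syn across the ynoate (carbocupration) and cold protonation of the alkenylcopper with retention places the new chain trans to the ester, giving the 2E geometry that later becomes the trans-epoxide.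

Step 5
Reactants: 10 ethyl (2E)-3-methyloct-2-en-6-ynoate
Product: 11 (2E)-3-methyloct-2-en-6-yn-1-ol
Conditions: i-Bu2AlH (2.2 equiv), CH2Cl2, −78 → 0 °C; aq. potassium sodium tartrate work-up
Reagents that add atoms: none
Why: 1,2-Reduction of the conjugated ester by the aluminium hydride gives the allylic alcohol, and the internal alkyne is inert at this temperature.

Step 6
Reactants: 11 (2E)-3-methyloct-2-en-6-yn-1-ol
Product: 13 (2E,6E)-7-iodo-3-methylocta-2,6-dien-1-ol, via alkenylzirconocene chloride 12 (not isolated)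
Conditions: Cp2Zr(H)Cl (3 equiv), THF, rt → 45 °C; then I2, THF, 0 °C
Reagents that add atoms: iodine, II
Why: Syn hydrozirconation of the methyl alkyne, equilibrated by excess reagent so that zirconium sits on the less hindered methyl-bearing carbon, then iodinolysis with retention should give the (E)-2-iodoalkene (a minor regioisomer would be removed by chromatography), while the trisubstituted alkene is inert and the hydroxyl is only zirconated.

Step 7
Reactants: 13 (2E,6E)-7-iodo-3-methylocta-2,6-dien-1-ol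
Product: 14 [(2R,3R)-3-[(3E)-4-iodopent-3-en-1-yl]-3-methyloxiran-2-yl]methanol
Conditions: Ti(OiPr)4 (10 mol%), D-(−)-diisopropyl tartrate (12 mol%), t-BuOOH, 4 Å molecular sieves, CH2Cl2, −20 °C
Reagents that add atoms: tert-butyl hydroperoxide, CC(C)(C)OO
Why: Sharpless asymmetric epoxidation touches only the allylic-alcohol alkene, and the D-tartrate ligand is expected to deliver oxygen to the face that gives the (2R,3R) epoxide (C3 and C4 of the target), trans because the alkene is E.

Step 8
Reactants: 14 the (2R,3R)-epoxy alcohol; 5 the imide ylide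
Product: 16 (R)-4-benzyl-3-{(2E)-3-[(2R,3R)-3-[(3E)-4-iodopent-3-en-1-yl]-3-methyloxiran-2-yl]prop-2-enoyl}oxazolidin-2-one, via epoxy aldehyde 15 (not isolated)
Conditions: PhI(OAc)2, TEMPO (10 mol%), CH2Cl2, rt; then 5, rt
Reagents that add atoms: none
Why: Oxoammonium (TEMPO) oxidation of the primary alcohol followed by in situ Wittig olefination with the stabilised ylide traps the sensitive epoxy aldehyde as the E-enimide without disturbing the epoxide stereocentres.

Step 9
Reactants: 16 the epoxy enimide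
Product: 17 (R)-4-benzyl-3-{3-[(2R,3R)-3-[(3E)-4-iodopent-3-en-1-yl]-3-methyloxiran-2-yl]propanoyl}oxazolidin-2-one
Conditions: 2-nitrobenzenesulfonohydrazide, Et3N, CH2Cl2, rt
Reagents that add atoms: none
Why: Diimide generated in situ transfers H2 concertedly to the disubstituted conjugated C1=C2 bond, whereas the trisubstituted vinyl iodide reacts far more slowly and the allylic epoxide cannot be hydrogenolysed by this reagent.

Step 10
Reactants: 18 (E)-but-2-en-1-ol
Product: 19 [(2S,3S)-3-methyloxiran-2-yl]methanol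
Conditions: Ti(OiPr)4 (5 mol%), L-(+)-diisopropyl tartrate (6 mol%), t-BuOOH, 4 Å molecular sieves, CH2Cl2, −20 °C
Reagents that add atoms: tert-butyl hydroperoxide, CC(C)(C)OO
Why: Sharpless asymmetric epoxidation of the E allylic alcohol with the L-tartrate ligand should give the (2S,3S) trans-epoxide, which fixes the oxygen-bearing centre that becomes C13.

Step 11
Reactants: 19 [(2S,3S)-3-methyloxiran-2-yl]methanol; 20 allylmagnesium bromide
Product: 21 (2R,3S)-3-methylhex-5-ene-1,2-diol
Conditions: 20 (2.5 equiv), CuI (10 mol%), THF, −40 → −20 °C; aq. NH4Cl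
Reagents that add atoms: none
Why: Copper-catalysed SN2 opening of the epoxy alkoxide at the less hindered methyl-bearing carbon with inversion sets C12 and leaves C13 untouched, giving the syn C12-methyl/C13-hydroxyl pattern (any 1,3-diol regioisomer would be separated).

Step 12
Reactants: 21 (2R,3S)-3-methylhex-5-ene-1,2-diol
Product: 22 (2R,3S)-1,2-bis(tert-butyldimethylsilyloxy)-3-methylhex-5-ene
Conditions: TBSCl (2.5 equiv), imidazole, DMF, rt → 40 °C
Reagents that add atoms: tert-butyldimethylsilyl chloride, CC(C)(C)[Si](C)(C)Cl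
Why: Exhaustive silylation of both hydroxyls under imidazole catalysis.

Step 13
Reactants: 22 the bis-silyl ether
Product: 23 (2R,3S)-2-(tert-butyldimethylsilyloxy)-3-methylhex-5-en-1-ol
Conditions: HF·pyridine, pyridine, THF, 0 °C
Reagents that add atoms: none
Why: The unhindered primary silyl ether is cleaved much faster by buffered fluoride than the secondary one next to the branched carbon, so the desilylation is site-selective.

Step 14
Reactants: 23 the primary alcohol
Product: 24 (2R,3S)-2-(tert-butyldimethylsilyloxy)-3-methylhex-5-enal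
Conditions: Dess–Martin periodinane, pyridine, CH2Cl2, 0 °C → rt; used at once
Reagents that add atoms: none
Why: Buffered Dess–Martin oxidation gives the α-silyloxy aldehyde without epimerising the adjacent centre.

Step 15
Reactants: 17 the epoxy imide; 24 the α-silyloxy aldehyde
Product: 26 (R)-4-benzyl-3-[(2R,3R,4R,5S)-4-(tert-butyldimethylsilyloxy)-3-hydroxy-2-{[(2R,3R)-3-[(3E)-4-iodopent-3-en-1-yl]-3-methyloxiran-2-yl]methyl}-5-methyloct-7-enoyl]oxazolidin-2-one, via boron enolate 25 (not isolated)
Conditions: Et3N (1.3 equiv) then Bu2BOTf (1.1 equiv), CH2Cl2, −78 → 0 °C; 24, −78 → 0 °C; pH 7 buffer, MeOH, H2O2, 0 °C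
Reagents that add atoms: none
Why: Evans syn-aldol, in which the Z-dibutylboron enolate reacts through a closed chair transition state with one enolate face shielded by the (R)-benzyl group, so C1 and C14 are set under reagent control as the syn pair needed for the cis ring fusion while C12 and C13 come in with the aldehyde; adding the amine before the boron triflate keeps free Lewis acid away from the epoxide.

Step 16
Reactants: 26 the syn-aldol adduct
Product: 27 (R)-4-benzyl-3-[(2R,3R,4R,5S)-4-(tert-butyldimethylsilyloxy)-2-{[(2R,3R)-3-[(3E)-4-iodopent-3-en-1-yl]-3-methyloxiran-2-yl]methyl}-5-methyl-3-(triethylsilyloxy)oct-7-enoyl]oxazolidin-2-one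
Conditions: Et3SiCl, imidazole, DMAP (cat.), DMF, rt
Reagents that add atoms: chlorotriethylsilane, CC[Si](Cl)(CC)CC
Why: Silylation under non-acidic conditions masks the C14 hydroxyl with a group that can later be removed selectively in the presence of the C13 TBS ether and the epoxide.

Step 17
Reactants: 27 the silylated imide
Product: 28 (2S,3R,4R,5S)-4-(tert-butyldimethylsilyloxy)-2-{[(2R,3R)-3-[(3E)-4-iodopent-3-en-1-yl]-3-methyloxiran-2-yl]methyl}-5-methyl-3-(triethylsilyloxy)oct-7-en-1-ol
Conditions: LiBH4, MeOH (1.5 equiv), THF, 0 °C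
Reagents that add atoms: none
Why: Borohydride attack at the exocyclic imide carbonyl cleaves the auxiliary reductively and gives the C15 primary alcohol without epimerising C1.

Step 18
Reactants: 28 the open-chain iodo alkene alcohol
Product: 30 (1S,3R,4R,7E,12S,13R,14R)-13-(tert-butyldimethylsilyloxy)-3,4-epoxy-1-(hydroxymethyl)-4,8,12-trimethyl-14-(triethylsilyloxy)cyclotetradec-7-ene, via alkylborane 29 (not isolated)
Conditions: 9-BBN (3 equiv), THF, rt; then slow addition to Pd(dppf)Cl2 (20 mol%), AsPh3, Cs2CO3, DMF/THF/H2O, 45 °C, 1 mM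
Reagents that add atoms: none
Why: Anti-Markovnikov hydroboration of the only terminal alkene and intramolecular B-alkyl Suzuki–Miyaura coupling with the C8 vinyl iodide (oxidative addition to zerovalent palladium, base-assisted transmetalation, reductive elimination with retention of alkene geometry) should close the 14-membered ring at C8–C9 under high dilution.

Step 19
Reactants: 30 the macrocyclic alcohol
Product: 31 (1R,3R,4R,7E,12S,13R,14R)-13-(tert-butyldimethylsilyloxy)-3,4-epoxy-4,8,12-trimethyl-14-(triethylsilyloxy)cyclotetradec-7-ene-1-carbaldehyde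
Conditions: Dess–Martin periodinane, pyridine, CH2Cl2, 0 °C; used at once
Reagents that add atoms: none
Why: Buffered Dess–Martin oxidation converts the C15 alcohol into the aldehyde without acid that could open the epoxide or base that could epimerise C1.

Step 20
Reactants: 31 the macrocyclic aldehyde; 32 dimethyl (1-diazo-2-oxopropyl)phosphonate
Product: 33 (1S,3R,4R,7E,12S,13R,14R)-13-(tert-butyldimethylsilyloxy)-3,4-epoxy-1-ethynyl-4,8,12-trimethyl-14-(triethylsilyloxy)cyclotetradec-7-ene
Conditions: K2CO3, MeOH, 0 °C → rt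
Reagents that add atoms: none
Why: Ohira–Bestmann homologation, in which methanolysis of the acetyl group frees the diazomethylphosphonate anion, which adds to the aldehyde, loses phosphate and N2 and rearranges by 1,2-hydride shift of the alkylidene carbene, should install the ethynyl group with C1 unchanged under these mild conditions.

Step 21
Reactants: 33 the bis-silylated alkyne
Product: 34 (1S,3R,4R,7E,12S,13R,14R)-13-(tert-butyldimethylsilyloxy)-3,4-epoxy-1-ethynyl-4,8,12-trimethylcyclotetradec-7-en-14-ol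
Conditions: HF·pyridine, pyridine, THF, 0 °C
Reagents that add atoms: none
Why: Buffered fluoride cleaves the triethylsilyl ether far faster than the hindered TBS ether, releasing C14–OH as the only free hydroxyl while the excess pyridine shields the epoxide from acid.

Step 22
Reactants: 34 the macrocyclic cis-1-ethynyl C14 alcohol; 35 carbon monoxide
Product: 36 13-O-(tert-butyldimethylsilyl)-13-deacetyleupalmerin (cis-fused α-methylene-γ-butyrolactone on C1/C14)
Conditions: PdCl2(PPh3)2 (10 mol%), SnCl2 (10 mol%, anhydrous), CO (3 atm), MeCN, 65 °C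
Reagents that add atoms: none
Why: Divalent palladium, made more electrophilic by the SnCl3 ligand that forms from SnCl2, takes up CO and the C14 hydroxyl to give an alkoxycarbonyl–palladium species, Pd–C16(=O)–O–C14. Syn insertion of the tethered C15≡C17 triple bond into the Pd–C16 bond then forms C16–C15 and closes the five-membered ring O–C16–C15–C1–C14 in a 5-exo-dig mode, and protonolysis of the alkenyl–palladium bond at C17 leaves the exocyclic methylene and regenerates divalent palladium. The closest known reaction is the PdCl2/phosphine/SnCl2 cyclocarbonylation of 3-butyn-1-ols to α-methylene-γ-butyrolactones. No stereocentre is created; the cis ring fusion is inherited from the syn C1/C14 relationship fixed by the aldol of step 15, which also holds the hydroxyl and the alkyne close enough for an easy closure. The step needs chemoselectivity for the γ-lactone, which is secured because C14–OH is the only free hydroxyl (C13 is a TBS ether) and the ethynyl group the only alkyne. It also needs the epoxide and the trisubstituted alkene to stay spectators, which is why the tin salt is kept catalytic and anhydrous in a neutral nitrile solvent at moderate temperature.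

Step 23
Reactants: 36 the silyl lactone
Product: 37 13-deacetyleupalmerin (free C13 hydroxyl)
Conditions: HF·pyridine, pyridine, THF, 0 °C → rt
Reagents that add atoms: none
Why: Fluoride-mediated cleavage of the secondary TBS ether under pyridine-buffered conditions avoids both an alkoxide next to the lactone and strong acid at the epoxide.

Step 24
Reactants: 37 13-deacetyleupalmerin
Product: 38 eupalmerin acetate
Conditions: Ac2O, pyridine, DMAP (cat.), CH2Cl2, 0 °C → rt
Reagents that add atoms: acetic anhydride, CC(=O)OC(C)=O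
Why: Nucleophile-catalysed acetylation of the secondary C13 hydroxyl under mild basic conditions that the epoxide and the methylene lactone tolerate.

**Compound list**

1 | (R)-4-benzyloxazolidin-2-one | O=C1N[C@H](Cc2ccccc2)CO1 | starting material
2 | bromoacetyl bromide | BrCC(Br)=O | starting material
3 | (R)-4-benzyl-3-(bromoacetyl)oxazolidin-2-one | O=C(CBr)N1[C@H](Cc2ccccc2)COC1=O | intermediate
4 | {2-[(R)-4-benzyl-2-oxooxazolidin-3-yl]-2-oxoethyl}triphenylphosphonium bromide | [Br-].O=C(C[P+](c1ccccc1)(c1ccccc1)c1ccccc1)N1[C@H](Cc2ccccc2)COC1=O | intermediate (not isolated)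
5 | (R)-4-benzyl-3-[(triphenylphosphoranylidene)acetyl]oxazolidin-2-one | O=C(C=P(c1ccccc1)(c1ccccc1)c1ccccc1)N1[C@H](Cc2ccccc2)COC1=O | intermediate
6 | pent-3-yn-1-ol | CC#CCCO | starting material
7 | 5-bromopent-2-yne | CC#CCCBr | intermediate
8 | ethyl but-2-ynoate | CC#CC(=O)OCC | starting material
9 | pent-3-ynylmagnesium bromide | CC#CCC[Mg]Br | intermediate (not isolated)
10 | ethyl (2E)-3-methyloct-2-en-6-ynoate | CC#CCC/C(C)=C/C(=O)OCC | intermediate
11 | (2E)-3-methyloct-2-en-6-yn-1-ol | CC#CCC/C(C)=C/CO | intermediate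
12 | (E)-alkenylzirconocene chloride from 11, zirconium on the methyl-bearing carbon, hydroxyl as its zirconocene chloride alkoxide (cyclopentadienyl rings drawn σ-bonded) | C/C(=C\CC/C(C)=C/CO[Zr](Cl)(C1C=CC=C1)C1C=CC=C1)[Zr](Cl)(C1C=CC=C1)C1C=CC=C1 | intermediate (not isolated)
13 | (2E,6E)-7-iodo-3-methylocta-2,6-dien-1-ol | I/C(C)=C/CC/C(C)=C/CO | intermediate
14 | [(2R,3R)-3-[(3E)-4-iodopent-3-en-1-yl]-3-methyloxiran-2-yl]methanol | I/C(C)=C/CC[C@@]1(C)O[C@@H]1CO | intermediate
15 | (2S,3R)-3-[(3E)-4-iodopent-3-en-1-yl]-3-methyloxirane-2-carbaldehyde | I/C(C)=C/CC[C@@]1(C)O[C@@H]1C=O | intermediate (not isolated)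
16 | (R)-4-benzyl-3-{(2E)-3-[(2R,3R)-3-[(3E)-4-iodopent-3-en-1-yl]-3-methyloxiran-2-yl]prop-2-enoyl}oxazolidin-2-one | I/C(C)=C/CC[C@@]1(C)O[C@@H]1/C=C/C(=O)N2[C@H](Cc3ccccc3)COC2=O | intermediate
17 | (R)-4-benzyl-3-{3-[(2R,3R)-3-[(3E)-4-iodopent-3-en-1-yl]-3-methyloxiran-2-yl]propanoyl}oxazolidin-2-one | I/C(C)=C/CC[C@@]1(C)O[C@@H]1CCC(=O)N2[C@H](Cc3ccccc3)COC2=O | intermediate
18 | (E)-but-2-en-1-ol | C/C=C/CO | starting material
19 | [(2S,3S)-3-methyloxiran-2-yl]methanol | OC[C@@H]1O[C@H]1C | intermediate
20 | allylmagnesium bromide | C=CC[Mg]Br | starting material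
21 | (2R,3S)-3-methylhex-5-ene-1,2-diol | OC[C@H](O)[C@@H](C)CC=C | intermediate
22 | (2R,3S)-1,2-bis(tert-butyldimethylsilyloxy)-3-methylhex-5-ene | CC(C)(C)[Si](C)(C)OC[C@H](O[Si](C)(C)C(C)(C)C)[C@@H](C)CC=C | intermediate
23 | (2R,3S)-2-(tert-butyldimethylsilyloxy)-3-methylhex-5-en-1-ol | OC[C@H](O[Si](C)(C)C(C)(C)C)[C@@H](C)CC=C | intermediate
24 | (2R,3S)-2-(tert-butyldimethylsilyloxy)-3-methylhex-5-enal | O=C[C@H](O[Si](C)(C)C(C)(C)C)[C@@H](C)CC=C | intermediate
25 | (Z)-dibutylboron enolate of imide 17 | CCCCB(CCCC)O/C(=C\C[C@H]1O[C@]1(C)CC/C=C(\C)I)N2[C@H](Cc3ccccc3)COC2=O | intermediate (not isolated)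
26 | (R)-4-benzyl-3-[(2R,3R,4R,5S)-4-(tert-butyldimethylsilyloxy)-3-hydroxy-2-{[(2R,3R)-3-[(3E)-4-iodopent-3-en-1-yl]-3-methyloxiran-2-yl]methyl}-5-methyloct-7-enoyl]oxazolidin-2-one | O=C(N1[C@H](Cc2ccccc2)COC1=O)[C@H](C[C@H]3O[C@]3(C)CC/C=C(\C)I)[C@@H](O)[C@H](O[Si](C)(C)C(C)(C)C)[C@@H](C)CC=C | intermediate
27 | 3-O-triethylsilyl ether of 26 (C14–OTES) | O=C(N1[C@H](Cc2ccccc2)COC1=O)[C@H](C[C@H]3O[C@]3(C)CC/C=C(\C)I)[C@@H](O[Si](CC)(CC)CC)[C@H](O[Si](C)(C)C(C)(C)C)[C@@H](C)CC=C | intermediate
28 | (2S,3R,4R,5S)-4-(tert-butyldimethylsilyloxy)-2-{[(2R,3R)-3-[(3E)-4-iodopent-3-en-1-yl]-3-methyloxiran-2-yl]methyl}-5-methyl-3-(triethylsilyloxy)oct-7-en-1-ol | OC[C@H](C[C@H]1O[C@]1(C)CC/C=C(\C)I)[C@@H](O[Si](CC)(CC)CC)[C@H](O[Si](C)(C)C(C)(C)C)[C@@H](C)CC=C | intermediate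
29 | C9 B-alkyl-9-BBN adduct of 28 (C15 hydroxyl as its 9-BBN borinate) | C1CCC2CCCC1B2OC[C@H](C[C@H]3O[C@]3(C)CC/C=C(\C)I)[C@@H](O[Si](CC)(CC)CC)[C@H](O[Si](C)(C)C(C)(C)C)[C@@H](C)CCCB4C5CCCC4CCC5 | intermediate (not isolated)
30 | (1S,3R,4R,7E,12S,13R,14R)-13-(tert-butyldimethylsilyloxy)-3,4-epoxy-1-(hydroxymethyl)-4,8,12-trimethyl-14-(triethylsilyloxy)cyclotetradec-7-ene (cembrane numbering) | OC[C@H]1[C@@H](O[Si](CC)(CC)CC)[C@H](O[Si](C)(C)C(C)(C)C)[C@@H](C)CCC/C(C)=C/CC[C@@]2(C)O[C@@H]2C1 | intermediate
31 | (1R,3R,4R,7E,12S,13R,14R)-13-(tert-butyldimethylsilyloxy)-3,4-epoxy-4,8,12-trimethyl-14-(triethylsilyloxy)cyclotetradec-7-ene-1-carbaldehyde (cembrane numbering) | O=C[C@H]1[C@@H](O[Si](CC)(CC)CC)[C@H](O[Si](C)(C)C(C)(C)C)[C@@H](C)CCC/C(C)=C/CC[C@@]2(C)O[C@@H]2C1 | intermediate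
32 | dimethyl (1-diazo-2-oxopropyl)phosphonate | CC(=O)C(=[N+]=[N-])P(=O)(OC)OC | starting material
33 | (1S,3R,4R,7E,12S,13R,14R)-13-(tert-butyldimethylsilyloxy)-3,4-epoxy-1-ethynyl-4,8,12-trimethyl-14-(triethylsilyloxy)cyclotetradec-7-ene (cembrane numbering) | C#C[C@H]1[C@@H](O[Si](CC)(CC)CC)[C@H](O[Si](C)(C)C(C)(C)C)[C@@H](C)CCC/C(C)=C/CC[C@@]2(C)O[C@@H]2C1 | intermediate
34 | (1S,3R,4R,7E,12S,13R,14R)-13-(tert-butyldimethylsilyloxy)-3,4-epoxy-1-ethynyl-4,8,12-trimethylcyclotetradec-7-en-14-ol (cembrane numbering; ethynyl and hydroxyl cis) | C#C[C@H]1[C@@H](O)[C@H](O[Si](C)(C)C(C)(C)C)[C@@H](C)CCC/C(C)=C/CC[C@@]2(C)O[C@@H]2C1 | intermediate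
35 | carbon monoxide | [C-]#[O+] | starting material
36 | 13-O-(tert-butyldimethylsilyl)-13-deacetyleupalmerin | C=C1C(=O)O[C@H]2[C@H](O[Si](C)(C)C(C)(C)C)[C@@H](C)CCC/C(C)=C/CC[C@@]3(C)O[C@@H]3C[C@@H]12 | intermediate
37 | 13-deacetyleupalmerin | C=C1C(=O)O[C@H]2[C@H](O)[C@@H](C)CCC/C(C)=C/CC[C@@]3(C)O[C@@H]3C[C@@H]12 | intermediate
38 | eupalmerin acetate | C=C1C(=O)O[C@H]2[C@H](OC(C)=O)[C@@H](C)CCC/C(C)=C/CC[C@@]3(C)O[C@@H]3C[C@@H]12 | target

**Step count**

Total: 24 steps. Longest linear sequence: 17 steps (steps 3–9, then 15–24; 6 → 7 → 10 → 11 → 13 → 14 → 16 → 17 → 26 → 27 → 28 → 30 → 31 → 33 → 34 → 36 → 37 → 38).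

**Steps most likely to fail, with fallbacks**

Step 22 (cyclocarbonylation). The Lewis-acidic tin co-catalyst or traces of HCl may open the trisubstituted epoxide, possibly by transannular attack of the C14 hydroxyl, or the macrocyclic alkynol may carbonylate too slowly. The fallback sets out from 34 and comes back at 36; it builds the lactone without CO and adds the methylene last. Anti-Markovnikov hydroboration of the ethynyl group with dicyclohexylborane (excess, to cover the hydroxyl) and oxidation with NaBO3·4H2O should give an aldehyde that closes on C14–OH to the lactol F1. Oxidation with TEMPO/PhI(OAc)2 would give the saturated cis-fused γ-lactone F2. Enolisation with LiN(SiMe3)2 and trapping with dimethylmethyleneammonium iodide (Eschenmoser's salt) would give the Mannich base F3. Quaternisation with MeI to the ammonium iodide F4 and elimination with NaHCO3 would then deliver 36.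

Step 18 (ring closure). The alkylborane may be lost by protodeboronation or β-hydride elimination, or may oligomerise, before the 14-membered ring forms. The fallback sets out from 17 (and uses 24) and comes back at 30; it moves the ring closure to C9=C10 by ring-closing metathesis. Stille coupling of 17 with tributyl(vinyl)stannane (Pd2(dba)3, AsPh3, DMF) would give the dienyl imide F5 with retention of geometry. The aldol of step 15 with 24 would give the aldol adduct F6, silylation as in step 16 its triethylsilyl ether F7, and LiBH4 reduction the primary alcohol F8. Ring-closing metathesis of F8 between the diene terminus and the allyl group with the second-generation Grubbs catalyst at high dilution would give the macrocyclic diene alcohol F9 with loss of ethene. Diimide (as in step 9) should then saturate the disubstituted C9=C10 bond in preference to the trisubstituted C7=C8 bond and reach 30.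

Step 15 (aldol). The boron triflate may open the trisubstituted epoxide during enolisation, and the intrinsic facial preference of the α-silyloxy aldehyde opposes the auxiliary, which may erode the selectivity. The fallback sets out from 13 (and uses 1 and 24) and comes back at 27; it carries the C3=C4 alkene through the aldol and epoxidises afterwards. Appel bromination of 13 (CBr4, PPh3) would give the allylic bromide F10. Alkylation of the lithium enolate of methyl acetate (LiN(i-Pr)2, THF, −78 °C) would give the methyl ester F11, and LiOH the acid F12. Acylation of 1 through the pivaloyl mixed anhydride (PivCl, Et3N, LiCl) would give the alkenyl imide F13. The aldol of step 15 with 24 would give the aldol adduct F14, and silylation its triethylsilyl ether F15. Shi epoxidation of F15 (D-fructose-derived ketone, KHSO5, K2CO3 buffer, MeCN/H2O, 0 °C) should prefer the electron-rich trisubstituted C3=C4 bond over the vinyl iodide and the terminal alkene, is expected to give the (3R,4R) epoxide, and returns to 27.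

**Further compounds**

F1 | step 22 | lactol from 34 (C14–O–C17H(OH)–C15H2–C1, cis-fused, anomers unspecified) | OC1O[C@H]2[C@H](O[Si](C)(C)C(C)(C)C)[C@@H](C)CCC/C(C)=C/CC[C@@]3(C)O[C@@H]3C[C@H]2C1
F2 | step 22 | saturated cis-fused γ-lactone (13-O-TBS, no methylene) | O=C1O[C@H]2[C@H](O[Si](C)(C)C(C)(C)C)[C@@H](C)CCC/C(C)=C/CC[C@@]3(C)O[C@@H]3C[C@H]2C1
F3 | step 22 | α-(dimethylaminomethyl) lactone (Mannich base, α-centre unspecified) | CN(C)CC1C(=O)O[C@H]2[C@H](O[Si](C)(C)C(C)(C)C)[C@@H](C)CCC/C(C)=C/CC[C@@]3(C)O[C@@H]3C[C@@H]12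
F4 | step 22 | trimethylammoniomethyl lactone iodide | [I-].C[N+](C)(C)CC1C(=O)O[C@H]2[C@H](O[Si](C)(C)C(C)(C)C)[C@@H](C)CCC/C(C)=C/CC[C@@]3(C)O[C@@H]3C[C@@H]12
F5 | step 18 | (R)-4-benzyl-3-{3-[(2R,3R)-3-methyl-3-[(3E)-4-methylhexa-3,5-dien-1-yl]oxiran-2-yl]propanoyl}oxazolidin-2-one | C=C/C(C)=C/CC[C@@]1(C)O[C@@H]1CCC(=O)N2[C@H](Cc3ccccc3)COC2=O
F6 | step 18 | syn-aldol adduct of F5 and 24 (as 26, vinyl in place of iodine) | O=C(N1[C@H](Cc2ccccc2)COC1=O)[C@H](C[C@H]3O[C@]3(C)CC/C=C(\C)C=C)[C@@H](O)[C@H](O[Si](C)(C)C(C)(C)C)[C@@H](C)CC=C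
F7 | step 18 | C14 triethylsilyl ether of F6 | O=C(N1[C@H](Cc2ccccc2)COC1=O)[C@H](C[C@H]3O[C@]3(C)CC/C=C(\C)C=C)[C@@H](O[Si](CC)(CC)CC)[C@H](O[Si](C)(C)C(C)(C)C)[C@@H](C)CC=C
F8 | step 18 | primary alcohol from F7 (as 28, vinyl in place of iodine) | OC[C@H](C[C@H]1O[C@]1(C)CC/C=C(\C)C=C)[C@@H](O[Si](CC)(CC)CC)[C@H](O[Si](C)(C)C(C)(C)C)[C@@H](C)CC=C
F9 | step 18 | macrocyclic 7E,9-diene alcohol (as 30 with an extra C9=C10 double bond, geometry unspecified) | OC[C@H]1[C@@H](O[Si](CC)(CC)CC)[C@H](O[Si](C)(C)C(C)(C)C)[C@@H](C)CC=C/C(C)=C/CC[C@@]2(C)O[C@@H]2C1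
F10 | step 15 | (2E,6E)-1-bromo-7-iodo-3-methylocta-2,6-diene | I/C(C)=C/CC/C(C)=C/CBr
F11 | step 15 | methyl (4E,8E)-9-iodo-5-methyldeca-4,8-dienoate | I/C(C)=C/CC/C(C)=C/CCC(=O)OC
F12 | step 15 | (4E,8E)-9-iodo-5-methyldeca-4,8-dienoic acid | I/C(C)=C/CC/C(C)=C/CCC(=O)O
F13 | step 15 | (R)-4-benzyl-3-[(4E,8E)-9-iodo-5-methyldeca-4,8-dienoyl]oxazolidin-2-one | I/C(C)=C/CC/C(C)=C/CCC(=O)N1[C@H](Cc2ccccc2)COC1=O
F14 | step 15 | (R)-4-benzyl-3-[(2R,3R,4R,5S)-4-(tert-butyldimethylsilyloxy)-3-hydroxy-2-[(2E,6E)-7-iodo-3-methylocta-2,6-dien-1-yl]-5-methyloct-7-enoyl]oxazolidin-2-one | O=C(N1[C@H](Cc2ccccc2)COC1=O)[C@H](C/C=C(C)/CC/C=C(\C)I)[C@@H](O)[C@H](O[Si](C)(C)C(C)(C)C)[C@@H](C)CC=C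
F15 | step 15 | C14 triethylsilyl ether of F14 | O=C(N1[C@H](Cc2ccccc2)COC1=O)[C@H](C/C=C(C)/CC/C=C(\C)I)[C@@H](O[Si](CC)(CC)CC)[C@H](O[Si](C)(C)C(C)(C)C)[C@@H](C)CC=C
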